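## Structural features

The target is a briarane-type diterpenoid. Cyclohexene ring A (C1, C10, C11, C12, C13, C14) shares the C1–C10 bond with a ten-membered carbocycle (C1 to C10), and a γ-lactone (C7–O–C19(=O)–C17–C8) is fused across C7–C8. C15, C16, C18 and C20 are the methyl groups on C1, C5, C17 and C11, and β is the face of ring A that carries C15. There are nine stereocentres: quaternary C1 (S) between C2 (S, acetate) and C10 (S, hydrogen trans to C15); C11 (R, methyl cis to C15) next to C12 (R, acetate trans to C20); the contiguous C7 (R), C8 (R, tertiary hydroxyl) and C9 (S, secondary hydroxyl); and C17 (R, methyl cis to the C8 hydroxyl). The ring fusion is trans, the lactone is trans-fused to the large ring, and C5=C6 is a tetrasubstituted chloroalkene with C4 and C7 cis (E by the sequence rule). Fragile elements are the allylic acetate at C12 beside C13=C14, the β-hydroxy lactone (dehydration, translactonisation to O9, epimerisation at C17), the C11 methyl whenever C12 is a carbonyl, and any pair of 1,6-related carbonyls in the ten-membered ring (transannular aldol). The real difficulty is a medium ring that contains a quaternary carbon, combined with the congested syn C15/C20 methyl pair and four oxygens (C2, C8, C9, C12) that must end as two acetates and two free hydroxyls. The feature exploited is that C2 and C7 both carry oxygen and are 1,6-related both ways round the large ring, so they can be the two carbons of a tetrasubstituted C2=C7 alkene shared by six-membered ring B (C1, C2, C7, C8, C9, C10) and ring C (C2 to C7). Cutting that bond unveils the ten-membered ring without a macrocyclisation, and ring C can come from a benzene ring.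

## Logic of the disconnections

49 to 48 to 46: the O–Si bond at C9 and then the O–acyl and O–Si bonds at C2 are cut (through 47). The free C8/C9 diol and the C2 acetate are made last because they are the most labile groups. The forward steps demand silyl ethers of graded lability and an acetylation that spares the tertiary C8 hydroxyl.

46 to 45 to 44: the C12–O bond is cut with inversion, then the C12–H bond. Hydride is expected to enter anti to C20 and give the wrong epimer, so one substitution step both inverts C12 and installs the acetate. The demand is clean SN2 at an allylic carbinol.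

44 to 41 to 39: the C13=C14 π bond is removed (through 43 and 42) and the C12 carbonyl goes back to a silyl ether (through 40). Ring A is thereby saturated for all earlier oxidative and electrophilic steps. The forward demand is kinetic enolisation toward C13 only, without epimerising C11.

39 to 37: the lactone C19–O bond and the C17–C18 bond are cut (through 38), giving a glycidic ester. Anti opening at C17 fixes C17 relative to C8, so lactone and methyl are both removed in one retron. The demand is cuprate attack α to the ester.

37 to 36 to 35: the C7–H bond and the oxirane oxygen are removed. Chelation fixes C7 from C8, and one epoxidation of an electron-poor alkene sets C8 and C17 together. The demand is facial control at C8 by the neighbouring C9 stereocentre.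

35 to 31 + 32: the C8=C17 bond is cut (through 34 and 33). A two-carbon electrophile is joined at the only enolisable α-carbon of the C7 ketone. The demand is kinetic deprotonation at C8 in preference to C4, and E geometry.

31 to 29: the C6–Cl bond is cut (through 30). Chlorine is introduced while C5=C6 is an enone and the molecule contains no other alkene.

29 to 28 to 27 to 26: the O–Si bond at C2, the C7 carbinol oxidation state and the C2–H bond are retraced. The neopentyl C2 ketone must be reduced under reagent control and masked before any enolate chemistry at C8, because C3 would otherwise enolise. The demand is a reduction that tolerates the enone and an allylic oxidation that regenerates only C7.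

26 to 25: the alkene is moved from C5=C6 back to C4=C5. The demand is that conjugation with the C7 carbonyl is preferred over conjugation with the C2 carbonyl.

25 to 22: C2 and C7 are reconnected as a tetrasubstituted alkene (through 24 and 23). The bicycle becomes a rigid tricycle, in which the ring A stereocentres can be set reliably, and the medium ring disappears from the problem. The demand is chemoselective cleavage in the presence of C4=C5.

22 to 21: the two sp3 carbons C3 and C6 are returned to a benzene ring. The skipped diene is exactly the dihydro product of a 1,2,4-trialkylbenzene, and the arene is inert through all earlier steps.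

21 to 20 to 18 to 17: the O–Si bond at C12, the C12–O and C11–H bonds (through 19) and the O–Si bond at C9 are cut. One syn addition to C11=C12 from the face opposite C15 sets both C11 and C12.

17 to 14: the C10–H bond is cut (through 16 and 15). The trans ring fusion is derived stereospecifically from an allylic C12 carbinol.

14 to 13 to 12 to 10: the C9–H and C12–H bonds, the C9 oxidation state and the C9–O bond are removed (through 11). Both carbinols come from one reduction anti to C15, and C9 oxygen comes from the γ-position of the ring A enone.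

10 to 5 + 6: the C1–C14 bond and the C10=C11 bond are cut (through 9, 8 and 7). This is the annulation that creates quaternary C1; the demand is absolute control at C1.

5 to 3 to 1: the carbonyl is transposed (through 4) and the C1–CH3 bond is cut (through 2), reaching a catalogue ketone.

## Other disconnections considered

Alternative 1: The cut is the C7–C8 bond together with the lactone C7–O bond, which divides the lactone sector into the cis dioxolanone acid A1 and the (E)-chloroenal A2. In the forward step the dianion of A1 adds through C8 to the aldehyde of A2, and acidification closes the γ-lactone to give A3.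
- In its favour: C8 is set by self-regeneration of a stereocentre (attack anti to the tert-butyl group), C17 comes from the chiral pool, and the chloroalkene geometry is fixed in an open chain. On the control of C8 and C17, and on convergence, it is better than the chosen plan, which relies on a facial preference at C8 in a medium ring.
- Against it: C7 still depends on the facial selectivity of the aldol. C9 arrives as a carboxyl carbon, so the C9–C10 bond and the C9 carbinol must be made later beside a ring-fusion centre. The ten-membered ring still has to be closed by bond formation, with the entropic and transannular cost that the chosen plan avoids.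
- Comparison: the two key steps are equally well founded mechanistically. In step economy A3 is short to reach, but ring A and a macrocyclisation must be added, so no overall saving is evident.

Alternative 2: The cut is the C1–C14 bond of ring A. In the forward step zerovalent palladium inserts into the (Z)-vinyl iodide of A4, and the aldehyde enolate is alkenylated to give the cyclohexene aldehyde A5 with quaternary C1.
- In its favour: C1 and the C13=C14 alkene are made together, and C12 carries its final configuration from open-chain stereocontrol. On this point it is better than the chosen plan, which spends four late steps on that alkene and on C12.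
- Against it: aldehyde enolates compete by self-aldol reaction, and the configuration at C1 rests only on the cyclisation transition state. A5 contains ring A alone, with C2 and C9 as one-carbon stubs, so the whole ten-membered ring and the lactone remain to be built, and a macrocyclisation is needed.
- Comparison: the chosen plan sets C1 with an auxiliary at the start and obtains the large ring from an existing bicycle. Alternative 2 is the equal of the chosen plan in the reliability of its individual key step, but it shifts the main difficulty to later steps.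

Alternative 3: The cut is the C1–C2 bond. In the forward step BF3·OEt2 activates the C2 aldehyde of A6, and C1, the γ-terminus of the ring A silyl dienol ether, attacks it; this closes the ten-membered ring and regenerates the C12 enone in A7.
- In its favour: the closure is late and convergent, the lactone and the chloroalkene are assembled in an open chain, and the C13=C14 enone appears without a separate dehydrogenation. On that last point it is better than the chosen plan.
- Against it: a ten-membered ring is closed while a quaternary carbon is formed. The γ-selectivity competes with α-attack at C13. C1 and C2 are both created in a macrocyclic transition state with no evident control element. A Lewis acid must spare a tertiary silyl ether and a β-silyloxy lactone.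
- Comparison: the chosen plan creates no stereocentre in its ring-forming event and needs no high dilution. Alternative 3 would be shorter after the ring closure, but it needs a long synthesis of A6 and carries the larger stereochemical risk.

Key step: step 12

Assumptions and remarks on the chemistry:
- Locants in all names follow the numbering of the target (C1 to C20); α and β refer to the face of C15.
- In step 3 the (R)-amine is assumed to give the (R)-diketone 9 (attack anti to the phenyl group of the auxiliary); should the sense be opposite, the (S)-amine is used.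
- Compounds 1, 6 and 32 are taken to be catalogue compounds.
- The key-step precursor 22 is a decahydrophenanthrene-type diene (two C=C bonds); the octahydrophenanthrene is its aromatic progenitor 21. The diene is reached by Birch reduction because an enone-derived ring C would enolise at the doubly activated C3 and would not give the skipped diene cleanly.
- C9 carries a triisopropylsilyl ether, C12 a triethylsilyl ether and, later, C2 a tert-butyldimethylsilyl ether, so that the three can be removed in the order C12, C2, C9.

## Steps

Step 1
Reactants: 1 6-methyl-3,4-dihydronaphthalen-1(2H)-one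
Product: 3 4,7-dimethyl-1,2-dihydronaphthalene, via tertiary alcohol 2 (not isolated)
Conditions: MeMgBr, THF, 0 °C to rt; then p-toluenesulfonic acid (cat.), toluene, 80 °C
Reagents that add atoms: methylmagnesium bromide, C[Mg]Br
Why: Grignard addition to the aryl ketone and acid-catalysed E1 dehydration of the tertiary benzylic alcohol 2 should give the conjugated styrene 3; no stereocentre is involved.

Step 2
Reactants: 3 4,7-dimethyl-1,2-dihydronaphthalene
Product: 5 1,6-dimethyl-3,4-dihydronaphthalen-2(1H)-one, via epoxide 4 (not isolated)
Conditions: 3-chloroperoxybenzoic acid, NaHCO3, CH2Cl2, 0 °C; then p-toluenesulfonic acid (cat.), toluene, 80 °C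
Reagents that add atoms: 3-chloroperoxybenzoic acid, OOC(=O)c1cccc(Cl)c1
Why: Prilezhaev epoxidation of the electron-rich styrene gives 4; acid opens it to the tertiary benzylic cation at C1 and a 1,2-hydride shift from the neighbouring carbon (Meinwald rearrangement) should give the 2-tetralone 5, racemic at the enolisable C1.

Step 3
Reactants: 5 1,6-dimethyl-3,4-dihydronaphthalen-2(1H)-one; 6 pent-1-en-3-one
Product: 10 (4aS)-1,4a,7-trimethyl-4,4a,9,10-tetrahydrophenanthren-2(3H)-one, via imine 7 (not isolated), via Michael adduct imine 8 (not isolated), via diketone 9 (not isolated)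
Conditions: (R)-1-phenylethylamine, p-toluenesulfonic acid (cat.), toluene, reflux with removal of water; 6, THF, rt; aq. AcOH; then NaOMe (cat.), MeOH, rt to 50 °C
Reagents that add atoms: none
Why: Robinson annulation in its chiral-imine variant: the enamine tautomer of 7 (conjugated with the arene) adds to 6 at the more substituted carbon through a cyclic, aza-ene-like transition state on the face anti to the phenyl group of the auxiliary, which sets quaternary C1. Hydrolysis gives 9 and methoxide closes ring A by aldol condensation (C10=C11); enantiomeric purity should be high and can be upgraded by crystallisation of 10.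

Step 4
Reactants: 10 (4aS)-1,4a,7-trimethyl-4,4a,9,10-tetrahydrophenanthren-2(3H)-one
Product: 12 9-hydroxy enone (both C9 epimers), via silyl dienol ether 11 (not isolated)
Conditions: t-BuMe2SiOTf, Et3N, CH2Cl2, 0 °C; then 3-chloroperoxybenzoic acid, NaHCO3, CH2Cl2, −20 °C; dilute aq. HCl work-up
Reagents that add atoms: 3-chloroperoxybenzoic acid, OOC(=O)c1cccc(Cl)c1
Why: Soft enolisation gives the linear dienol ether 11 by γ-deprotonation at C9, and the peracid attacks its electron-rich γ-terminus (Rubottom-type γ-oxidation) to return the enone with a C9 hydroxyl. The C9 configuration is irrelevant because the carbinol is oxidised in the next step.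

Step 5
Reactants: 12 9-hydroxy enone (both C9 epimers)
Product: 13 tricyclic 10-ene-9,12-dione
Conditions: Dess–Martin periodinane, NaHCO3, CH2Cl2, 0 °C to rt
Reagents that add atoms: none
Why: Dess–Martin oxidation of the allylic C9 alcohol gives the ene-dione and merges the C9 epimers into one compound.

Step 6
Reactants: 13 tricyclic 10-ene-9,12-dione
Product: 14 tricyclic 10-ene-9β,12β-diol
Conditions: NaBH4, CeCl3·7H2O, MeOH/CH2Cl2, −78 °C
Reagents that add atoms: none
Why: Luche reduction (1,2-selective) of both carbonyls; hydride should reach C9 and C12 from the α face, anti to the pseudoaxial C15 methyl, as in the reduction of steroidal 4-ene-3,6-diones to 3β,6β-diols.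

Step 7
Reactants: 14 tricyclic 10-ene-9β,12β-diol
Product: 17 trans-fused 11-en-9β-ol, via sulfonylhydrazine 15 (not isolated), via allylic diazene 16 (not isolated)
Conditions: PPh3, diethyl azodicarboxylate, 2-nitrobenzenesulfonylhydrazide, N-methylmorpholine, −30 °C to rt
Reagents that add atoms: none
Why: A Mitsunobu reaction at the less hindered C12 hydroxyl (the C9 hydroxyl is syn to C15) installs the sulfonylhydrazine with inversion; loss of sulfinic acid gives the 12α-diazene 16. Its retro-ene loss of N2 (allylic diazene rearrangement) delivers hydrogen suprafacially to the α face of C10 and moves the alkene to C11=C12, so the trans ring fusion follows stereospecifically from C12.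

Step 8
Reactants: 17 trans-fused 11-en-9β-ol
Product: 18 9β-triisopropylsilyl ether of 17
Conditions: i-Pr3SiOTf, 2,6-lutidine, CH2Cl2, 0 °C to rt
Reagents that add atoms: triisopropylsilyl trifluoromethanesulfonate, CC(C)[Si](OS(=O)(=O)C(F)(F)F)(C(C)C)C(C)C
Why: Silylation of the hindered axial alcohol with a silyl triflate; the robust triisopropylsilyl group is meant to outlast the other silyl ethers and adds shielding to the β face.

Step 9
Reactants: 18 9β-triisopropylsilyl ether of 17
Product: 20 9β-triisopropylsilyloxy-11β-methyl-12α-ol, via alkylborane 19 (not isolated)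
Conditions: BH3·THF, THF, 0 °C to rt; then NaOH, H2O2, 0 °C to rt
Reagents that add atoms: hydrogen peroxide, OO
Why: Hydroboration–oxidation: borane should add to the trisubstituted C11=C12 bond from the α face (the β face is blocked by C15 and the 9β-silyloxy group), with boron at C12 and hydrogen at C11. Oxidation with retention then gives the 12α-hydroxyl and the 11β-methyl group.

Step 10
Reactants: 20 9β-triisopropylsilyloxy-11β-methyl-12α-ol
Product: 21 12α-triethylsilyl ether of 20
Conditions: Et3SiOTf, 2,6-lutidine, CH2Cl2, −78 to 0 °C
Reagents that add atoms: triethylsilyl trifluoromethanesulfonate, CC[Si](CC)(CC)OS(=O)(=O)C(F)(F)F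
Why: Silylation; the labile triethylsilyl ether masks C12 through the reduction and the ozonolysis and can later be removed in the presence of the other silyl ethers.

Step 11
Reactants: 21 12α-triethylsilyl ether of 20
Product: 22 tricyclic 2(7),4-diene
Conditions: Li, NH3 (l), THF, t-BuOH, −78 to −33 °C; then NH4Cl
Reagents that add atoms: none
Why: Birch reduction of the 1,2,4-trialkylbenzene ring C: protonation should occur at the two unsubstituted, para-related carbons C3 and C6, which leaves all alkyl-bearing carbons on the C2=C7 and C4=C5 double bonds. The homobenzylic silyl ether and saturated ring A are inert to the dissolving metal.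

Step 12
Reactants: 22 tricyclic 2(7),4-diene
Product: 25 ten-membered 4-ene-2,7-dione fused to ring A, via primary ozonide 23 (not isolated), via secondary ozonide 24 (not isolated)
Conditions: O3 (1.0 equiv, titrated solution in CH2Cl2), NaHCO3, CH2Cl2, −78 °C; then Me2S, −78 °C to rt
Reagents that add atoms: ozone, [O-][O+]=O
Why: Ozone adds as a 1,3-dipole to the most electron-rich, tetrasubstituted C2=C7 bond to give 23, which fragments (Criegee mechanism) to a ketone and a carbonyl oxide that recombine to 24; Me2S reduces 24 to the two ketones. The closest known reaction type is the ozonolysis of the ring-fusion alkene of octalins to cyclodecane-1,6-diones. The ten-membered ring is not closed by bond formation: it appears when the bond shared by rings B and C is cut, so its size is fixed by the substrate and no dilution is needed. No stereocentre is created, and C1, C9, C10, C11 and C12 are untouched. The selectivity needed is chemoselectivity for C2=C7 over the trisubstituted C4=C5 bond. It rests on the higher substitution of C2=C7, on one equivalent of ozone delivered cold as a titrated solution, and on ring A being saturated so that C4=C5 is the only competitor. Quaternary C1 blocks enolisation of the C2 ketone toward ring A, the work-up is buffered, and 25 is used at once to limit transannular aldol reaction.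

Step 13
Reactants: 25 ten-membered 4-ene-2,7-dione fused to ring A
Product: 26 5-ene-2,7-dione
Conditions: 1,8-diazabicyclo[5.4.0]undec-7-ene (0.2 equiv), CH2Cl2, 0 °C to rt
Reagents that add atoms: none
Why: Base-catalysed isomerisation of the β,γ-unsaturated ketone through the dienolate formed at the doubly activated C6. The trisubstituted C5=C6 enone conjugated with the unhindered C7 carbonyl should be the thermodynamic sink over the disubstituted C3=C4 isomer conjugated with the neopentyl C2 carbonyl; the cis ring geometry is kept.

Step 14
Reactants: 26 5-ene-2,7-dione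
Product: 27 (2S)-5-ene-2,7-diol (C7 epimers)
Conditions: (R)-1-methyl-3,3-diphenyltetrahydro-1H,3H-pyrrolo[1,2-c][1,3,2]oxazaborole (1 equiv), catecholborane, toluene, −40 to 0 °C; then MeOH, aq. NaOH
Reagents that add atoms: none
Why: Corey–Bakshi–Shibata reduction: the C2 ketone has a tert-alkyl flank (C1) and a methylene flank (C3), the ideal large/small pair, so the (R)-oxazaborolidine should set (2S) under reagent control. The enone carbonyl is reduced as well, with a configuration that does not matter; catecholborane is chosen because it does not hydroborate the alkene at this temperature.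

Step 15
Reactants: 27 (2S)-5-ene-2,7-diol (C7 epimers)
Product: 28 (2S)-2-hydroxy-5-en-7-one
Conditions: MnO2 (activated, excess), CH2Cl2, rt
Reagents that add atoms: none
Why: MnO2 oxidises only the allylic C7 alcohol back to the enone and leaves the saturated neopentyl C2 alcohol. The product is silylated without delay, because a free C2 hydroxyl can add transannularly to the enone.

Step 16
Reactants: 28 (2S)-2-hydroxy-5-en-7-one
Product: 29 2-tert-butyldimethylsilyl ether of 28
Conditions: t-BuMe2SiOTf, 2,6-lutidine, CH2Cl2, −78 to 0 °C
Reagents that add atoms: tert-butyldimethylsilyl trifluoromethanesulfonate, CC(C)(C)[Si](C)(C)OS(=O)(=O)C(F)(F)F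
Why: A silyl triflate with a weak hindered base protects the neopentyl alcohol without enolising the enone; this group is intermediate in lability between the C12 and C9 silyl ethers.

Step 17
Reactants: 29 2-tert-butyldimethylsilyl ether of 28
Product: 31 6-chloro-5-en-7-one, via dichloride 30 (not isolated)
Conditions: PhICl2, pyridine, CH2Cl2, 0 °C to rt
Reagents that add atoms: (dichloroiodo)benzene, ClI(Cl)c1ccccc1
Why: Ionic addition of chlorine to the only alkene gives 30, and pyridine removes the acidic C6 hydrogen with loss of the tertiary C5 chloride (E1cb); this is the classical chlorination–dehydrochlorination of β,β-disubstituted enones. The cis ring geometry (C4 and C7 cis) should be the preferred one in the ten-membered ring.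

Step 18
Reactants: 31 6-chloro-5-en-7-one; 32 ethyl 2-oxoacetate
Product: 35 (E)-8-alkylidene keto ester, via aldol adduct 33 (not isolated), via mesylate 34 (not isolated)
Conditions: LiN(SiMe3)2, THF, −78 °C; 32, −78 °C; then MeSO2Cl, Et3N, −78 to 0 °C
Reagents that add atoms: none
Why: Aldol condensation: kinetic deprotonation of the α′-methylene C8 (faster than γ-deprotonation at C4) and addition to the very electrophilic aldehyde give 33. Mesylation and E1cb elimination through the C7 enolate should give the (E)-alkylidene, with the ester anti to the C7 carbonyl.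

Step 19
Reactants: 35 (E)-8-alkylidene keto ester
Product: 36 8,17-epoxy keto ester
Conditions: t-BuOOH, 1,8-diazabicyclo[5.4.0]undec-7-ene, CH2Cl2, 0 °C
Reagents that add atoms: tert-butyl hydroperoxide, CC(C)(C)OO
Why: Weitz–Scheffer epoxidation: tert-butylperoxide adds to C17 of the doubly activated alkene and the C8 enolate closes the oxirane, far faster than any reaction at the hindered chloroenone. With the C9 hydrogen eclipsing the alkene (A(1,3) strain against the ester), oxygen should reach C8 on the face anti to the C9 silyloxy group, which is the configuration of the target; the E geometry is carried into the trans glycidic ester.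

Step 20
Reactants: 36 8,17-epoxy keto ester
Product: 37 (7R)-8,17-epoxy alcohol
Conditions: Zn(BH4)2, Et2O, −20 °C
Reagents that add atoms: none
Why: Chelation-controlled reduction: zinc bridges the C7 carbonyl and the oxirane oxygen, and hydride should attack from the side of the small oxirane carbon C17, anti to C9 and to the body of the ring, giving the epoxy alcohol with (7R); the ester and the chloroalkene are inert.

Step 21
Reactants: 37 (7R)-8,17-epoxy alcohol
Product: 39 γ-lactone with free C8 hydroxyl, via hydroxy ester 38 (not isolated)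
Conditions: Me2CuLi (from MeLi and CuI, excess), Et2O, −40 to 0 °C; aq. NH4Cl
Reagents that add atoms: lithium dimethylcuprate, C[Cu-]C.[Li+]
Why: Cuprate opening of a glycidic ester at the carbon α to the ester (C17) by SN2 with inversion, then lactonisation of the C7 alkoxide onto the ester. Because the trans-epoxide is opened anti, ring closure after rotation about C8–C17 places the new methyl cis to the C8 hydroxyl, as in the target.

Step 22
Reactants: 39 γ-lactone with free C8 hydroxyl
Product: 41 12-ketone, via C12 alcohol 40 (not isolated)
Conditions: pyridinium p-toluenesulfonate, MeOH/CH2Cl2, 0 °C to rt; evaporate; then Dess–Martin periodinane, NaHCO3, CH2Cl2, 0 °C to rt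
Reagents that add atoms: none
Why: Mild acid methanolysis removes only the triethylsilyl ether, and Dess–Martin oxidation gives the C12 ketone; buffered, non-enolising conditions protect the axial C11 methyl.

Step 23
Reactants: 41 12-ketone
Product: 44 13-en-12-one, via bis-silyl enol ether 42 (not isolated), via C8 silyl ether enone 43 (not isolated)
Conditions: LiN(SiMe3)2 (2.3 equiv), Me3SiCl, Et3N, THF, −78 °C; Pd(OAc)2 (1.1 equiv), MeCN, rt; then citric acid, MeOH/H2O
Reagents that add atoms: none
Why: Saegusa–Ito oxidation: the amide base takes the hydroxyl proton and then, kinetically, the less hindered C13 hydrogen of the only ketone; the C11 hydrogen is poorly aligned and the lactone α-hydrogen is much less acidic. Pd(OAc)2 dehydrogenates the silyl enol ether to the C13=C14 enone, and mild acid cleaves the tertiary trimethylsilyl ether.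

Step 24
Reactants: 44 13-en-12-one
Product: 45 12β-allylic alcohol
Conditions: NaBH4, CeCl3·7H2O, MeOH, −78 °C
Reagents that add atoms: none
Why: Luche reduction (1,2); hydride should attack C12 from the α face, anti to the adjacent β-oriented C20 methyl and the β-oriented C9 branch, which gives the 12β alcohol, the epimer of the target. The lactone is not reduced at this temperature.

Step 25
Reactants: 45 12β-allylic alcohol
Product: 46 12α-acetate
Conditions: PPh3, diisopropyl azodicarboxylate, AcOH, toluene, 0 °C to rt
Reagents that add atoms: acetic acid, CC(=O)O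
Why: Mitsunobu reaction with acetic acid: SN2 displacement of the activated allylic hydroxyl with inversion installs the 12α-acetate in one operation. SN2′ attack at the neopentyl C14 is disfavoured, and the tertiary C8 hydroxyl does not react.

Step 26
Reactants: 46 12α-acetate
Product: 48 2,12-diacetate 9-silyl ether, via C2 alcohol 47 (not isolated)
Conditions: HF·pyridine, pyridine, THF, 0 °C to rt; then Ac2O, 4-(dimethylamino)pyridine (cat.), pyridine, 0 °C
Reagents that add atoms: acetic anhydride, CC(=O)OC(C)=O
Why: Fluoride cleaves the tert-butyldimethylsilyl ether at C2 while the more robust and more hindered triisopropylsilyl ether at C9 stays; acetylation of the secondary C2 alcohol follows, and the tertiary C8 hydroxyl should not be acylated at 0 °C.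

Step 27
Reactants: 48 2,12-diacetate 9-silyl ether
Product: 49 CNP0296164.1
Conditions: HF·pyridine, THF, rt to 40 °C
Reagents that add atoms: none
Why: Final desilylation under acidic fluoride conditions, which should leave both acetates, the allylic system and the lactone intact.

## Compound list

1 | 6-methyl-3,4-dihydronaphthalen-1(2H)-one | Cc1ccc2c(c1)CCCC2=O | starting material
2 | 1,6-dimethyl-1,2,3,4-tetrahydronaphthalen-1-ol (racemic) | Cc1ccc2c(c1)CCCC2(C)O | intermediate
3 | 4,7-dimethyl-1,2-dihydronaphthalene | CC1=CCCc2cc(C)ccc12 | intermediate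
4 | 5,7b-dimethyl-1a,2,3,7b-tetrahydronaphtho[1,2-b]oxirene (racemic epoxide of 3) | CC12OC1CCc1cc(C)ccc12 | intermediate
5 | 1,6-dimethyl-3,4-dihydronaphthalen-2(1H)-one (racemic) | CC1C(=O)CCc2cc(C)ccc12 | intermediate
6 | pent-1-en-3-one (ethyl vinyl ketone) | CCC(=O)C=C | starting material
7 | (R)-1-phenylethyl imine of 5 (reacts as its enamine tautomer) | CC1C(=N[C@H](C)c3ccccc3)CCc2cc(C)ccc12 | intermediate
8 | (R)-1-phenylethyl imine of diketone 9 (imine at the ring carbonyl) | CCC(=O)CC[C@@]1(C)C(=N[C@H](C)c3ccccc3)CCc2cc(C)ccc21 | intermediate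
9 | (R)-1,6-dimethyl-1-(3-oxopentyl)-3,4-dihydronaphthalen-2(1H)-one | CCC(=O)CC[C@@]1(C)C(=O)CCc2cc(C)ccc21 | intermediate
10 | (4aS)-1,4a,7-trimethyl-4,4a,9,10-tetrahydrophenanthren-2(3H)-one (ring A enone, C12=O, C10=C11, aromatic ring C) | O=C1CC[C@]2(C)c3ccc(C)cc3CCC2=C1C | intermediate
11 | 12-(tert-butyldimethylsilyloxy)-9,11-diene from 10 (linear silyl dienol ether) | CC1=C(O[Si](C)(C)C(C)(C)C)CC[C@]2(C)c3ccc(C)cc3CC=C12 | intermediate
12 | 9-hydroxy derivative of enone 10, both C9 epimers | O=C1CC[C@]2(C)c3ccc(C)cc3CC(O)C2=C1C | intermediate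
13 | tricyclic 10-ene-9,12-dione | O=C1CC[C@]2(C)c3ccc(C)cc3CC(=O)C2=C1C | intermediate
14 | tricyclic 10-ene-9β,12β-diol | O[C@H]1CC[C@]2(C)c3ccc(C)cc3C[C@@H](O)C2=C1C | intermediate
15 | 12α-[N-amino-N-(2-nitrophenylsulfonyl)amino]-10-en-9β-ol | NN([C@@H]1CC[C@]2(C)c3ccc(C)cc3C[C@@H](O)C2=C1C)S(=O)(=O)c1ccccc1[N+](=O)[O-] | intermediate
16 | 12α-diazenyl-10-en-9β-ol (monoalkyl diazene) | N=N[C@@H]1CC[C@]2(C)c3ccc(C)cc3C[C@@H](O)C2=C1C | intermediate
17 | trans-fused 11-en-9β-ol (10α-H) | CC1=CCC[C@]2(C)c3ccc(C)cc3C[C@@H](O)[C@@H]12 | intermediate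
18 | 9β-triisopropylsilyl ether of 17 | CC1=CCC[C@]2(C)c3ccc(C)cc3C[C@@H](O[Si](C(C)C)(C(C)C)C(C)C)[C@@H]12 | intermediate
19 | 12α-boryl-11β-methyl adduct of 18 (alkylborane) | C[C@H]1[C@H](B)CC[C@]2(C)c3ccc(C)cc3C[C@@H](O[Si](C(C)C)(C(C)C)C(C)C)[C@@H]12 | intermediate
20 | 9β-triisopropylsilyloxy-11β-methyl-12α-ol (10α-H, aromatic ring C) | C[C@H]1[C@H](O)CC[C@]2(C)c3ccc(C)cc3C[C@@H](O[Si](C(C)C)(C(C)C)C(C)C)[C@@H]12 | intermediate
21 | 12α-triethylsilyl ether of 20 (octahydrophenanthrene type) | C[C@H]1[C@H](O[Si](CC)(CC)CC)CC[C@]2(C)c3ccc(C)cc3C[C@@H](O[Si](C(C)C)(C(C)C)C(C)C)[C@@H]12 | intermediate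
22 | tricyclic 2(7),4-diene with 9β-triisopropylsilyloxy and 12α-triethylsilyloxy groups (decahydrophenanthrene type) | CC1=CCC2=C(C1)C[C@@H](O[Si](C(C)C)(C(C)C)C(C)C)[C@H]1[C@@H](C)[C@H](O[Si](CC)(CC)CC)CC[C@@]12C | intermediate
23 | primary ozonide (1,2,3-trioxolane) across C2–C7 of 22 | CC1=CCC2(OOO3)C3(C1)C[C@@H](O[Si](C(C)C)(C(C)C)C(C)C)[C@H]1[C@@H](C)[C@H](O[Si](CC)(CC)CC)CC[C@@]12C | intermediate
24 | secondary ozonide (1,2,4-trioxolane bridging C2 and C7) | CC1=CCC2(OO3)OC3(C1)C[C@@H](O[Si](C(C)C)(C(C)C)C(C)C)[C@H]1[C@@H](C)[C@H](O[Si](CC)(CC)CC)CC[C@@]12C | intermediate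
25 | ten-membered 2,7-dione fused to ring A with cis C4=C5 | O=C1C/C=C(C)\CC(=O)C[C@@H](O[Si](C(C)C)(C(C)C)C(C)C)[C@H]2[C@@H](C)[C@H](O[Si](CC)(CC)CC)CC[C@@]21C | intermediate
26 | 2,7-dione with conjugated cis C5=C6 | O=C1CC/C(C)=C\C(=O)C[C@@H](O[Si](C(C)C)(C(C)C)C(C)C)[C@H]2[C@@H](C)[C@H](O[Si](CC)(CC)CC)CC[C@@]21C | intermediate
27 | (2S)-5-ene-2,7-diol, C7 epimers | O[C@H]1CC/C(C)=C\C(O)C[C@@H](O[Si](C(C)C)(C(C)C)C(C)C)[C@H]2[C@@H](C)[C@H](O[Si](CC)(CC)CC)CC[C@@]21C | intermediate
28 | (2S)-2-hydroxy-5-en-7-one | O[C@H]1CC/C(C)=C\C(=O)C[C@@H](O[Si](C(C)C)(C(C)C)C(C)C)[C@H]2[C@@H](C)[C@H](O[Si](CC)(CC)CC)CC[C@@]21C | intermediate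
29 | 2-tert-butyldimethylsilyl ether of 28 | CC(C)(C)[Si](C)(C)O[C@H]1CC/C(C)=C\C(=O)C[C@@H](O[Si](C(C)C)(C(C)C)C(C)C)[C@H]2[C@@H](C)[C@H](O[Si](CC)(CC)CC)CC[C@@]21C | intermediate
30 | 5,6-dichloro-7-ketone from 29 | CC(C)(C)[Si](C)(C)O[C@H]1CCC(C)(Cl)C(Cl)C(=O)C[C@@H](O[Si](C(C)C)(C(C)C)C(C)C)[C@H]2[C@@H](C)[C@H](O[Si](CC)(CC)CC)CC[C@@]21C | intermediate
31 | 6-chloro-5-en-7-one (C4 and C7 cis) | CC(C)(C)[Si](C)(C)O[C@H]1CC/C(C)=C(/Cl)C(=O)C[C@@H](O[Si](C(C)C)(C(C)C)C(C)C)[C@H]2[C@@H](C)[C@H](O[Si](CC)(CC)CC)CC[C@@]21C | intermediate
32 | ethyl 2-oxoacetate (ethyl glyoxylate) | CCOC(=O)C=O | starting material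
33 | aldol adduct: 8-(2-ethoxy-1-hydroxy-2-oxoethyl) derivative of 31 | CC(C)(C)[Si](C)(C)O[C@H]1CC/C(C)=C(/Cl)C(=O)C(C(O)C(=O)OCC)[C@@H](O[Si](C(C)C)(C(C)C)C(C)C)[C@H]2[C@@H](C)[C@H](O[Si](CC)(CC)CC)CC[C@@]21C | intermediate
34 | methanesulfonate of 33 | CC(C)(C)[Si](C)(C)O[C@H]1CC/C(C)=C(/Cl)C(=O)C(C(OS(C)(=O)=O)C(=O)OCC)[C@@H](O[Si](C(C)C)(C(C)C)C(C)C)[C@H]2[C@@H](C)[C@H](O[Si](CC)(CC)CC)CC[C@@]21C | intermediate
35 | (E)-8-(2-ethoxy-2-oxoethylidene)-6-chloro-5-en-7-one | CC(C)(C)[Si](C)(C)O[C@H]1CC/C(C)=C(/Cl)C(=O)/C(=C/C(=O)OCC)[C@@H](O[Si](C(C)C)(C(C)C)C(C)C)[C@H]2[C@@H](C)[C@H](O[Si](CC)(CC)CC)CC[C@@]21C | intermediate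
36 | 8,17-epoxide of 35 (trans glycidic ester, C8–O as in the target) | CC(C)(C)[Si](C)(C)O[C@H]1CC/C(C)=C(/Cl)C(=O)[C@]3(O[C@@H]3C(=O)OCC)[C@@H](O[Si](C(C)C)(C(C)C)C(C)C)[C@H]2[C@@H](C)[C@H](O[Si](CC)(CC)CC)CC[C@@]21C | intermediate
37 | (7R)-alcohol of 36 | CC(C)(C)[Si](C)(C)O[C@H]1CC/C(C)=C(/Cl)[C@H](O)[C@]3(O[C@@H]3C(=O)OCC)[C@@H](O[Si](C(C)C)(C(C)C)C(C)C)[C@H]2[C@@H](C)[C@H](O[Si](CC)(CC)CC)CC[C@@]21C | intermediate
38 | 7,8-diol ethyl ester with (17R)-methyl | CC(C)(C)[Si](C)(C)O[C@H]1CC/C(C)=C(/Cl)[C@H](O)[C@@](O)([C@@H](C)C(=O)OCC)[C@@H](O[Si](C(C)C)(C(C)C)C(C)C)[C@H]2[C@@H](C)[C@H](O[Si](CC)(CC)CC)CC[C@@]21C | intermediate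
39 | γ-lactone (C7–O–C19) with free C8 hydroxyl; 2-O-TBS, 9-O-TIPS, 12α-O-TES | CC(C)(C)[Si](C)(C)O[C@H]1CC/C(C)=C(/Cl)[C@@H]2OC(=O)[C@H](C)[C@@]2(O)[C@@H](O[Si](C(C)C)(C(C)C)C(C)C)[C@H]2[C@@H](C)[C@H](O[Si](CC)(CC)CC)CC[C@@]21C | intermediate
40 | 12α-alcohol from 39 | CC(C)(C)[Si](C)(C)O[C@H]1CC/C(C)=C(/Cl)[C@@H]2OC(=O)[C@H](C)[C@@]2(O)[C@@H](O[Si](C(C)C)(C(C)C)C(C)C)[C@H]2[C@@H](C)[C@H](O)CC[C@@]21C | intermediate
41 | 12-ketone | CC(C)(C)[Si](C)(C)O[C@H]1CC/C(C)=C(/Cl)[C@@H]2OC(=O)[C@H](C)[C@@]2(O)[C@@H](O[Si](C(C)C)(C(C)C)C(C)C)[C@H]2[C@@H](C)C(=O)CC[C@@]21C | intermediate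
42 | 8-O-trimethylsilyl 12-trimethylsilyl enol ether (C12=C13) | CC(C)(C)[Si](C)(C)O[C@H]1CC/C(C)=C(/Cl)[C@@H]2OC(=O)[C@H](C)[C@@]2(O[Si](C)(C)C)[C@@H](O[Si](C(C)C)(C(C)C)C(C)C)[C@H]2[C@@H](C)C(O[Si](C)(C)C)=CC[C@@]21C | intermediate
43 | 8-O-trimethylsilyl 13-en-12-one | CC(C)(C)[Si](C)(C)O[C@H]1CC/C(C)=C(/Cl)[C@@H]2OC(=O)[C@H](C)[C@@]2(O[Si](C)(C)C)[C@@H](O[Si](C(C)C)(C(C)C)C(C)C)[C@H]2[C@@H](C)C(=O)C=C[C@@]21C | intermediate
44 | 13-en-12-one with free C8 hydroxyl | CC(C)(C)[Si](C)(C)O[C@H]1CC/C(C)=C(/Cl)[C@@H]2OC(=O)[C@H](C)[C@@]2(O)[C@@H](O[Si](C(C)C)(C(C)C)C(C)C)[C@H]2[C@@H](C)C(=O)C=C[C@@]21C | intermediate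
45 | 12β-allylic alcohol | CC(C)(C)[Si](C)(C)O[C@H]1CC/C(C)=C(/Cl)[C@@H]2OC(=O)[C@H](C)[C@@]2(O)[C@@H](O[Si](C(C)C)(C(C)C)C(C)C)[C@H]2[C@@H](C)[C@@H](O)C=C[C@@]21C | intermediate
46 | 12α-acetate (2-O-TBS, 9-O-TIPS) | CC(C)(C)[Si](C)(C)O[C@H]1CC/C(C)=C(/Cl)[C@@H]2OC(=O)[C@H](C)[C@@]2(O)[C@@H](O[Si](C(C)C)(C(C)C)C(C)C)[C@H]2[C@@H](C)[C@H](OC(C)=O)C=C[C@@]21C | intermediate
47 | 2-alcohol (12α-acetate, 9-O-TIPS) | O[C@H]1CC/C(C)=C(/Cl)[C@@H]2OC(=O)[C@H](C)[C@@]2(O)[C@@H](O[Si](C(C)C)(C(C)C)C(C)C)[C@H]2[C@@H](C)[C@H](OC(C)=O)C=C[C@@]21C | intermediate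
48 | 2,12-diacetate 9-triisopropylsilyl ether | CC(=O)O[C@H]1CC/C(C)=C(/Cl)[C@@H]2OC(=O)[C@H](C)[C@@]2(O)[C@@H](O[Si](C(C)C)(C(C)C)C(C)C)[C@H]2[C@@H](C)[C@H](OC(C)=O)C=C[C@@]21C | intermediate
49 | CNP0296164.1, (1S,2S,5E,7R,8R,9S,10S,11R,12R,17R) in the numbering used here | CC(=O)O[C@H]1CC/C(C)=C(/Cl)[C@@H]2OC(=O)[C@H](C)[C@@]2(O)[C@@H](O)[C@H]2[C@@H](C)[C@H](OC(C)=O)C=C[C@@]21C | target

## Step count and least certain steps

Total step count: 27. Longest linear sequence: 27 (the route is fully linear; 6 and 32 are purchased).

Step 12 (key step). The most likely failure is loss of chemoselectivity: ozone has only a modest intrinsic preference for a tetrasubstituted over a trisubstituted alkene, so C4=C5 may be cleaved as well, and the 1,6-dione may undergo transannular aldol reaction during work-up. Fallback: from 22, epoxidation with one equivalent of 3-chloroperoxybenzoic acid, which discriminates more strongly in favour of the tetrasubstituted bond, should give the 2,7-epoxide F1. Periodic acid in aqueous THF then opens the epoxide and cleaves the glycol, returning to the route at 25.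

Step 7. Activation may occur at the wrong hydroxyl or at both, because 14 carries two allylic carbinols; elimination to a diene may also compete with substitution at the hindered C12. Fallback: from 14, selective acetylation of the more accessible C12 hydroxyl gives the 12-monoacetate F2, silylation of C9 gives the 12-acetate 9-triisopropylsilyl ether F3, and methanolysis (K2CO3, MeOH) gives the 12β-ol 9-silyl ether F4. This has a single free hydroxyl and enters the same allylic diazene rearrangement, to come back at 18.

Step 13. Isomerisation may run toward the wrong carbonyl (C3=C4 conjugated with C2) because both allylic methylenes are activated, and the dienolates may close transannular aldols. Fallback: from 25, pyrrolidine condenses only with the unhindered C7 ketone (the neopentyl C2 ketone does not form an enamine) to give the linear C7 dienamine F5. Buffered hydrolysis protonates it at C4 and releases the conjugated enone, returning at 26.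

Step 19. Poor facial selectivity at C8 is the main stereochemical risk of the lactone sector, since it depends on the conformation of a ten-membered ring; base-induced migration of the alkene toward C9 may also occur. Fallback: from 31, the C8 lithium enolate is alkylated with ethyl (R)-2-(trifluoromethylsulfonyloxy)propanoate (SN2 with inversion, fixing C17) to give the keto ester F6. Enolisation with KN(SiMe3)2 and oxidation with 2-(phenylsulfonyl)-3-phenyloxaziridine give the tertiary α-hydroxy ketone F7, in which C8 is set by a different event (attack on a ring enolate). Zn(BH4)2 reduction and lactonisation through 38 return at 39.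

Step 23. Enolisation may not be selective (C11 epimerisation, lactone α-deprotonation), and the dehydrogenation may stall on the hindered substrate. Fallback: from 41, direct aerobic dehydrogenation with palladium bis(trifluoroacetate) and dimethyl sulfoxide under O2 in AcOH needs no strong base and makes no new intermediate; it returns at 44.

Step 25. Substitution at the hindered allylic carbinol may be slow or may be diverted to elimination or allylic transposition; the premise that step 24 gives the 12β alcohol may also fail. Fallback: from 44, a reagent-controlled Corey–Bakshi–Shibata reduction with the oxazaborolidine enantiomer matched to the α-alcohol gives the 12α-allylic alcohol F8, which is acetylated with Ac2O and pyridine, returning at 46.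

## Further compounds

F1 | step 12 | 2,7-epoxide of diene 22 | CC1=CCC2(O3)C3(C1)C[C@@H](O[Si](C(C)C)(C(C)C)C(C)C)[C@H]1[C@@H](C)[C@H](O[Si](CC)(CC)CC)CC[C@@]12C
F2 | step 7 | 12β-monoacetate of diol 14 | CC(=O)O[C@H]1CC[C@]2(C)c3ccc(C)cc3C[C@@H](O)C2=C1C
F3 | step 7 | 12β-acetate 9β-triisopropylsilyl ether | CC(=O)O[C@H]1CC[C@]2(C)c3ccc(C)cc3C[C@@H](O[Si](C(C)C)(C(C)C)C(C)C)C2=C1C
F4 | step 7 | 12β-ol 9β-triisopropylsilyl ether | O[C@H]1CC[C@]2(C)c3ccc(C)cc3C[C@@H](O[Si](C(C)C)(C(C)C)C(C)C)C2=C1C
F5 | step 13 | C7 pyrrolidine dienamine of dione 25 | O=C1CC=C(C)C=C(N3CCCC3)C[C@@H](O[Si](C(C)C)(C(C)C)C(C)C)[C@H]2[C@@H](C)[C@H](O[Si](CC)(CC)CC)CC[C@@]21C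
F6 | step 19 | 8-[(R)-1-ethoxy-1-oxopropan-2-yl] ketone from 31 | CC(C)(C)[Si](C)(C)O[C@H]1CC/C(C)=C(/Cl)C(=O)C([C@@H](C)C(=O)OCC)[C@@H](O[Si](C(C)C)(C(C)C)C(C)C)[C@H]2[C@@H](C)[C@H](O[Si](CC)(CC)CC)CC[C@@]21C
F7 | step 19 | 8-hydroxy derivative of F6 (tertiary α-hydroxy ketone) | CC(C)(C)[Si](C)(C)O[C@H]1CC/C(C)=C(/Cl)C(=O)[C@@](O)([C@@H](C)C(=O)OCC)[C@@H](O[Si](C(C)C)(C(C)C)C(C)C)[C@H]2[C@@H](C)[C@H](O[Si](CC)(CC)CC)CC[C@@]21C
F8 | step 25 | 12α-allylic alcohol (epimer of 45) | CC(C)(C)[Si](C)(C)O[C@H]1CC/C(C)=C(/Cl)[C@@H]2OC(=O)[C@H](C)[C@@]2(O)[C@@H](O[Si](C(C)C)(C(C)C)C(C)C)[C@H]2[C@@H](C)[C@H](O)C=C[C@@]21C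
F0 | step 23 | none | none
A1 | alternative 1 | cis-2-(2-tert-butyl-5-oxo-1,3-dioxolan-4-yl)propanoic acid | CC(C)(C)[C@H]1OC(=O)[C@H](O1)[C@@H](C)C(=O)O
A2 | alternative 1 | (E)-2-chloro-6-(4-methoxybenzyloxy)-3-methylhex-2-enal | O=C/C(Cl)=C(/C)CCCOCc1ccc(OC)cc1
A3 | alternative 1 | spiro dioxolanone γ-lactone carrying C2–C9 and C17–C19 | CC(C)(C)[C@H]1OC(=O)[C@]2(O1)[C@@H](C)C(=O)O[C@H]2/C(Cl)=C(/C)CCCOCc3ccc(OC)cc3
A4 | alternative 2 | (Z)-vinyl iodide α-methyl aldehyde (open-chain precursor of ring A, C1 epimers) | O=CC(C)[C@@H](COCc1ccc(OC)cc1)[C@@H](C)[C@H](O[Si](C)(C)C(C)(C)C)/C=C\I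
A5 | alternative 2 | ring A aldehyde with quaternary C1 | O=C[C@@]1(C)C=C[C@@H](O[Si](C)(C)C(C)(C)C)[C@H](C)[C@@H]1COCc1ccc(OC)cc1
A6 | alternative 3 | seco C2 aldehyde with ring A silyl dienol ether | O=CCC/C(C)=C(/Cl)[C@@H]1OC(=O)[C@H](C)[C@@]1(O[Si](C)(C)C)[C@@H](O[Si](C)(C)C(C)(C)C)[C@@H]1C(C)=CC=C(O[Si](C)(C)C(C)(C)C)[C@@H]1C
A7 | alternative 3 | bicyclic C12 enone with C2 alcohol | O[C@H]1CC/C(C)=C(/Cl)[C@@H]2OC(=O)[C@H](C)[C@@]2(O[Si](C)(C)C)[C@@H](O[Si](C)(C)C(C)(C)C)[C@H]2[C@@H](C)C(=O)C=C[C@@]21C
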